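**Retrosynthetic overview**
- The ketone is made last, by allylic oxidation of a triol monoacetate. No base-labile acetoxy enone is carried through the route.
- Key disconnection: the tertiary and side-chain C–O bonds come from one suprafacial osmium dihydroxylation of an exocyclic alkene, anti to the two ring oxygens. The alkene-geometry problem becomes a choice of which ring carbinol keeps the acetate.
- That choice, and the absolute configuration, are made by lipase alcoholysis of a racemic cis-diacetate.
- The two ring C–O bonds come from singlet oxygen [4+2] addition to 6-tetradecylfulvene, followed by O–O reduction and acetylation.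
- The carbon skeleton comes from cyclopentadiene and pentadecanal. The carbocycle is bought; the only ring formed is a transient dioxabicycloheptene, opened in the same flask.

Assumption: cyclopentadiene counts as purchased (cracked from commercial dicyclopentadiene just before use). Each racemic compound is drawn as the enantiomer that is carried on to the target.

**Step 1**
Reactants: 1 cyclopentadiene; 2 pentadecanal
Product: 3 6-tetradecylfulvene (5-pentadecylidenecyclopenta-1,3-diene)
Conditions: pyrrolidine (0.2 equiv), MeOH/THF 3:1, 0 °C to rt; AcOH quench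
Reagents that add atoms: none
Why: Pyrrolidine-catalysed fulvene condensation (Thiele/Stone–Little type), in which the iminium ion of 2 is attacked by 1 and loss of the amine gives the fulvene with all twenty skeletal carbons and no stereocenter.

**Step 2**
Reactants: 3 6-tetradecylfulvene
Product: 6 racemic cis-2-pentadecylidenecyclopent-4-ene-1,3-diyl diacetate, via fulvene endoperoxide 4 (not isolated), via cis-diol 5 (not isolated)
Conditions: O2, rose bengal (1 mol %), CH2Cl2/MeOH 3:1, green LED, −40 °C, stop when the yellow colour fades; thiourea (2.2 equiv) in MeOH, −40 °C to rt; filter, concentrate; Ac2O (3 equiv), pyridine, DMAP (5 mol %), CH2Cl2, 0 °C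
Reagents that add atoms: dioxygen, O=O; acetic anhydride, CC(=O)OC(C)=O
Why: Singlet-oxygen [4+2] cycloaddition (Schenck-type photooxygenation) across the ring diene makes both ring C–O bonds on one face, thiourea cleaves the O–O bond of labile 4 with retention to cis-diol 5, and exhaustive acetylation gives stable 6, which is racemic only because the chain points towards one of the two carbinol carbons.

**Step 3**
Reactants: 6 racemic cis-2-pentadecylidenecyclopent-4-ene-1,3-diyl diacetate
Product: 7 (1S,4R,5E)-4-hydroxy-5-pentadecylidenecyclopent-2-en-1-yl acetate (free OH syn to the chain, acetate on the carbon syn to the vinylic H, OH and OAc cis)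
Conditions: Candida antarctica lipase B on acrylic resin (Novozym 435), MeOH (5 equiv), MTBE, 20 °C, to full consumption of 6; SiO2 chromatography removes the (5Z) isomer
Reagents that add atoms: none
Why: Proposed new method: regiodivergent lipase alcoholysis of a racemic, pseudo-meso bis-allylic diacetate; the serine hydrolase forms its acetyl-enzyme only from the ester whose carbinol carbon has the configuration it already prefers in the parent meso cis-cyclopent-4-ene-1,3-diyl diacetate (flat ring CH=CH in the small pocket, C2 side towards the entrance), so in the drawn enantiomer of 6 it frees the carbinol syn to the chain and keeps the acetate at the future C4 in the correct absolute sense, whereas the antipode loses its other acetate and ends as the separable (5Z) isomer (maximum yield of 7 is 50 %); ent-7 could form only by attack on an ester that is both wrongly configured and chain-shielded, which protects the ee; closest known reaction types are the lipase desymmetrising alcoholysis of the parent meso diacetate and parallel kinetic resolution.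

**Step 4**
Reactants: 7 (1S,4R,5E)-4-hydroxy-5-pentadecylidenecyclopent-2-en-1-yl acetate
Product: 8 (1S,4R,5S)-4,5-dihydroxy-5-[(1S)-1-hydroxypentadecyl]cyclopent-2-en-1-yl acetate
Conditions: K2OsO2(OH)4 (2 mol %), (DHQ)2PHAL (5 mol %), NMO (1.2 equiv), acetone/H2O 5:1, 0 °C; Na2SO3 quench
Reagents that add atoms: N-methylmorpholine N-oxide, C[N+]1([O-])CCOCC1; water, O
Why: Ligand-accelerated osmium dihydroxylation (Sharpless ligand, Upjohn reoxidant) adds suprafacially to the more electron-rich trisubstituted exocyclic alkene rather than the cis-disubstituted ring alkene, from the face opposite both allylic oxygens (Kishi model), which is also the face the DHQ ligand selects by the mnemonic, so the tertiary OH ends trans to the acetate and, because the chain is syn to the free carbinol, the side-chain carbinol is (S).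

**Step 5**
Reactants: 8 (1S,4R,5S)-4,5-dihydroxy-5-[(1S)-1-hydroxypentadecyl]cyclopent-2-en-1-yl acetate
Product: 9 (1S,5R)-5-hydroxy-5-[(1S)-1-hydroxypentadecyl]-4-oxocyclopent-2-en-1-yl acetate (target)
Conditions: activated MnO2 (15 equiv), CH2Cl2, rt
Reagents that add atoms: none
Why: Chemoselective allylic alcohol oxidation on activated MnO2, in which only the ring carbinol is allylic, so the saturated secondary OH, the tertiary OH and the acetate stay untouched under neutral conditions and none of the three remaining stereocenters is disturbed.

**Compound list**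
1 | cyclopentadiene | C1C=CC=C1 | starting material
2 | pentadecanal | CCCCCCCCCCCCCCC=O | starting material
3 | 6-tetradecylfulvene | CCCCCCCCCCCCCCC=C1C=CC=C1 | intermediate
4 | racemic 7-pentadecylidene-2,3-dioxabicyclo[2.2.1]hept-5-ene (fulvene endoperoxide) | CCCCCCCCCCCCCC/C=C1/[C@@H]2C=C[C@H]1OO2 | intermediate
5 | racemic cis-(1R*,3S*)-2-pentadecylidenecyclopent-4-ene-1,3-diol, chain syn to C1 | CCCCCCCCCCCCCC/C=C1/[C@@H](O)C=C[C@H]1O | intermediate
6 | racemic cis-(1R*,3S*)-2-pentadecylidenecyclopent-4-ene-1,3-diyl diacetate, chain syn to C1 | CCCCCCCCCCCCCC/C=C1/[C@@H](OC(C)=O)C=C[C@H]1OC(C)=O | intermediate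
7 | (1S,4R,5E)-4-hydroxy-5-pentadecylidenecyclopent-2-en-1-yl acetate | CCCCCCCCCCCCCC/C=C1/[C@@H](OC(C)=O)C=C[C@H]1O | intermediate
8 | (1S,4R,5S)-4,5-dihydroxy-5-[(1S)-1-hydroxypentadecyl]cyclopent-2-en-1-yl acetate | CCCCCCCCCCCCCC[C@H](O)[C@]1(O)[C@H](O)C=C[C@@H]1OC(C)=O | intermediate
9 | (1S,5R)-5-hydroxy-5-[(1S)-1-hydroxypentadecyl]-4-oxocyclopent-2-en-1-yl acetate | CCCCCCCCCCCCCC[C@H](O)[C@]1(O)C(=O)C=C[C@@H]1OC(C)=O | target

**Step count**
Total steps: 5. Longest linear sequence: 5.

**Steps most likely to fail**

Step 3 (the proposed new step). The lipase may refuse the ester that is shielded by the cis chain. The fallback sets out from 6 and comes back at 7.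
- K2CO3/MeOH at 0 °C returns racemic diol 5.
- A classical acylative lipase resolution follows (Novozym 435, vinyl butanoate 0.6 equiv, MTBE). By the size rule it esterifies the open carbinol of the unwanted enantiomer to (1R,4S,5E)-4-hydroxy-5-pentadecylidenecyclopent-2-en-1-yl butanoate F1.
- The same resolution leaves (1R,3S)-2-pentadecylidenecyclopent-4-ene-1,3-diol (chain syn to C1) F2. The refusal of the shielded site that defeats step 3 is what keeps F2 untouched here.
- After chromatography, F2 is monoacetylated under steric control at the open carbinol (Ac2O 1.0 equiv, 2,4,6-collidine, CH2Cl2, −40 °C) to give 7.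

Step 4. The ring alkene may compete, or double dihydroxylation may occur. The fallback sets out from 7 and comes back at 9.
- The order of oxidations is reversed. MnO2 in CH2Cl2 first gives (1S,5Z)-4-oxo-5-pentadecylidenecyclopent-2-en-1-yl acetate F3.
- In F3 the disubstituted ring alkene is the electron-poorer enone bond.
- OsO4 (cat.), NMO and citric acid in t-BuOH/H2O then dihydroxylate the alkyl-bearing exocyclic bond anti to the acetate and give 9 directly.
- The acidic buffer suppresses Z/E isomerisation and acetyl shift.

Step 2. Endoperoxide 4 may rearrange, or the ene reaction may compete, before reduction. The fallback sets out from 2 and comes back at 5.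
- Racemic 4-(tert-butyldimethylsilyloxy)cyclopent-2-en-1-one F4 is deprotonated with LiN(iPr)2 (THF, −78 °C) and added to 2. This gives racemic trans-4-(tert-butyldimethylsilyloxy)-5-(1-hydroxypentadecyl)cyclopent-2-en-1-one F5.
- MsCl/Et3N gives the corresponding methanesulfonate F6.
- DBU gives racemic (5E)-4-(tert-butyldimethylsilyloxy)-5-pentadecylidenecyclopent-2-en-1-one F7.
- Luche reduction (NaBH4, CeCl3·7H2O, MeOH, −78 °C), anti to the silyl ether, gives racemic cis-4-(tert-butyldimethylsilyloxy)-5-pentadecylidenecyclopent-2-en-1-ol F8.
- Bu4NF frees 5, which is acetylated to 6 as in the last stage of step 2.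
- Either alkylidene geometry would lead to the same racemic 5.

**Further compounds**
F1 | step 3 | (1R,4S,5E)-4-hydroxy-5-pentadecylidenecyclopent-2-en-1-yl butanoate | CCCCCCCCCCCCCC/C=C1/[C@H](OC(=O)CCC)C=C[C@@H]1O
F2 | step 3 | (1R,3S)-2-pentadecylidenecyclopent-4-ene-1,3-diol, chain syn to C1, single enantiomer | CCCCCCCCCCCCCC/C=C1/[C@@H](O)C=C[C@H]1O
F3 | step 4 | (1S,5Z)-4-oxo-5-pentadecylidenecyclopent-2-en-1-yl acetate | CCCCCCCCCCCCCC/C=C1/[C@@H](OC(C)=O)C=CC1=O
F4 | step 2 | racemic 4-(tert-butyldimethylsilyloxy)cyclopent-2-en-1-one (purchased) | O=C1C=CC(O[Si](C)(C)C(C)(C)C)C1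
F5 | step 2 | racemic trans-4-(tert-butyldimethylsilyloxy)-5-(1-hydroxypentadecyl)cyclopent-2-en-1-one (carbinol epimers) | CCCCCCCCCCCCCCC(O)[C@@H]1C(=O)C=C[C@H]1O[Si](C)(C)C(C)(C)C
F6 | step 2 | methanesulfonate of F5 | CCCCCCCCCCCCCCC(OS(C)(=O)=O)[C@@H]1C(=O)C=C[C@H]1O[Si](C)(C)C(C)(C)C
F7 | step 2 | racemic (5E)-4-(tert-butyldimethylsilyloxy)-5-pentadecylidenecyclopent-2-en-1-one | CCCCCCCCCCCCCC/C=C1/C(=O)C=C[C@H]1O[Si](C)(C)C(C)(C)C
F8 | step 2 | racemic cis-4-(tert-butyldimethylsilyloxy)-5-pentadecylidenecyclopent-2-en-1-ol | CCCCCCCCCCCCCC/C=C1/[C@@H](O)C=C[C@H]1O[Si](C)(C)C(C)(C)C
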